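The readings were generated by integration with made-up constants; the scatter is artificial.

What stays the same from run to run, as long as both hands react at one fixed ratio of rates, is the logarithm of what is left of one hand divided by that of the other. Two chemists dispute the new flask over this.

| flask | left-handed substrate | right-handed substrate | solid reagent | free catalyst | remark | time |
|---|---|---|---|---|---|---|
| Sunday's | 0.031 M | 0.031 M | 0.022 M | 0.22 mM | run made earlier |  |
| Saturday's | 0.048 M | 0.048 M | 0.022 M | 0.22 mM | run made earlier |  |
| flask | 0.022 M | 0.022 M | 0.0220 M | 0.22 mM |  | 2.5 d |

| run | time / d | right-handed substrate / % | left-handed substrate / % | left-handed product / % |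
|---|---|---|---|---|
| Sunday's | 0.125 | 44.1 | 33.6 | 16.5 |
| Sunday's | 0.417 | 39.8 | 26.8 | 25.4 |
| Sunday's | 0.625 | 39.2 | 26.0 | 24.2 |
| Sunday's | 1.04 | 40.6 | 26.1 | 24.9 |
| Sunday's | 1.67 | 39.4 | 25.7 | 24.3 |
| Sunday's | 2.08 | 39.9 | 26.7 | 24.3 |
| Sunday's | 2.50 | 40.0 | 26.0 | 25.0 |
| Saturday's | 0.125 | 44.6 | 38.6 | 13.8 |
| Saturday's | 0.417 | 43.9 | 33.2 | 15.9 |
| Saturday's | 0.625 | 42.5 | 34.1 | 16.3 |
| Saturday's | 1.04 | 42.9 | 34.6 | 14.8 |
| Saturday's | 1.67 | 45.3 | 34.3 | 15.8 |
| Saturday's | 2.08 | 44.0 | 32.2 | 16.1 |
| Saturday's | 2.50 | 42.2 | 33.9 | 16.2 |

(scatter of a reading: 1 percentage point)

- free catalyst is single-handed; left-handed substrate and right-handed substrate are mirror images of each other, charged as a racemate, each of them at the stated concentration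
- given per volume of solution although it is solid: solid reagent
- at the start none of the solid reagent is in solution

1. whether the excess of right-handed substrate over left-handed substrate among what is left of the two reaches 95% by 2.5 d (yes / no)
2. the highest excess of right-handed substrate over left-handed substrate among what is left of the two up to 2.5 d

The first chemist looks at the charge: the flask has 0.0220 M of solid reagent against 0.022 M of left-handed substrate, the same amount. If the left-handed substrate took the whole reagent, the excess of right-handed substrate would reach 100%.

The second chemist replaces each flat stretch of the runs by its mean over the last 6 readings. Sunday's run then holds 39.8% right-handed and 26.2% left-handed substrate. Saturday's run holds 43.5% and 33.7%. On Sunday the right-handed substrate has lost 10 percentage points of the two together, against a scatter of 1 point, so both hands share the reagent.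

Taken against each hand's own charge, the ratio reads 2.83 on Sunday and 2.81 on Saturday. I keep the mean 2.82 as the hand ratio (the selectivity factor): the logarithm of the share of left-handed substrate left, divided by the logarithm of the share of right-handed substrate left.

The substrate consumed is 0.0211 M on Sunday and 0.0219 M on Saturday, close to the solid reagent, which looks like the limiting reagent. If the flask stops at their mean, 0.0215 M, the hand ratio leaves 68.3% of the right-handed and 34.1% of the left-handed substrate, each of its own charge. My excess is therefore 33.4%, below the 95% wanted.

The forecast says no and 35%, a little above mine, on the ground “so the reagent limits the reaction”.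

The simulation gives no and 31.9%, which is 1.5 points below my reckoning.

    partner + free catalyst + left-handed substrate → free catalyst + left-handed product (k = 1.70 × 10⁵ L² mol⁻² h⁻¹)
    partner + free catalyst + right-handed substrate → free catalyst + right-handed product (k = 62000 L² mol⁻² h⁻¹)
    2 partner → self-condensation product (k = 2.70 L mol⁻¹ h⁻¹)
    free catalyst → spent catalyst (k = 0.0580 h⁻¹)
    solid reagent ⇌ partner, rate k5*(cs5 - [partner]) while solid is left; crystals form when [partner] > cs5 (solubility = 11.0 mM, k = 0.890 h⁻¹)

By 0.250 d the dissolving of solid reagent in the flask had 100% of its turnover behind it, and the two substrates reacted with the partner while free catalyst fell to 70.6%, half their turnover being done by 0.112 d and 0.130 d. At 2.50 d the flask keeps 35% and 68% of its two hands, a hand ratio of 2.72. The neighbour with 0.055 M of solid reagent comes nearer the first chemist's 100%, though both hands react there, with 39.9% standing as right-handed product at 2.50 d: from its 20% of right-handed substrate, the kept ratio gives an excess of 89.7%, and that flask reaches 88.3%, with 1.3% of left-handed substrate left.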